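**Last reading.** Green's last reading stood at 56.1% of its charge, at 71 min. The ochre flask had the same charge and ran to 280 min, so I asked what the rest of that time could add.

| flask | substrate | free catalyst | time |
|---|---|---|---|
| green | 300 mM | 15.0 mM |  |
| amber | 300 mM | 30.0 mM |  |
| blue | 900 mM | 15.0 mM |  |
| ochre | 300 mM | 15.0 mM | 280 min |

- green run (time / min: [product] / mM): 4.0: 39.2; 12: 93.2; 23: 130.4; 37: 155.4; 53: 166.4; 71: 168.3
- amber run (time / min: [product] / mM): 4.0: 143.0; 12: 237.1; 23: 249.4; 37: 251.1; 53: 250.9; 71: 257.6
- blue run (time / min: [product] / mM): 4.0: 59.9; 12: 126.7; 23: 176.7; 37: 205.9; 53: 225.2; 71: 232.6

(each reading ± 2 mM)

- reaction order in [substrate] at the outset, round the charge of the green run, defined at two percent of the substrate turned into product (one fixed amount of product, the same in the runs compared)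
- reaction order in [free catalyst] at the outset, round the charge of the green run, defined at two percent of the substrate turned into product
- product in the ochre run at 280 min, as a share of the substrate charged

- Overall: substrate -> product, with free catalyst as catalyst.
- Constant volume, constant temperature.
- What is held in complexes is read along with the free species.
- An order is taken over about fifteen percent of the charge, up and down.

**Turned round.** For full turnover, ochre needed a mean of 0.00210 /min, as a share of its charge, after 71 min. Green's last interval gave 3.52 × 10⁻⁴ /min, with a scatter of 5.24 × 10⁻⁴ /min. The need lay 3.34 scatters above that reading.

**Closing gap.** I took the gap as the final share minus the share made, and let it shrink in proportion to itself. Integrated, this is an exponential. Its fade constant, the fraction of the gap closed per minute, read 0.0645 /min from green's readings at 4.0 min and 23 min, with the last reading as final share. On this law the gap halved every 10.7 min, and the outset rate, as a share of the charge, is this constant times the final share. From the 4.0 min reading, the law left 0.571% of the charge to come after 71 min. I therefore expected 56.7% in ochre.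

**The forecast.** It gave 57%, with orders 0.4 in substrate and 2 in free catalyst, and read the stop thus: “This points to catalyst death rather than equilibrium”.

**The result.** Ochre gave 57.9%. Round green's charge, the orders were 0.55 in substrate and 2.1 in free catalyst.

    free catalyst + substrate ⇌ catalyst-substrate complex, settled at all times (1.050 /M)
    catalyst-substrate complex + free catalyst → product + 2 free catalyst (307.2 /M/min)
    catalyst-substrate complex → spent catalyst + substrate (0.05958 /min)
    2 substrate → homo dimer (0.1356 /M/min)

At green's charge, the homo dimer step by itself gives substrate a first half-life of 12.3 min. Ochre ended 1.8 percentage points above green's last reading, where the law had left 0.571% to come. In blue, green's fade constant times blue's last share gives an outset rate of 0.0167 /min, as a share of blue's charge. Blue's rate where its product equalled two percent of green's substrate was 0.0187 /min, as the same share.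

All runs come from a simulation with constants of no real substance; the scatter is artificial.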